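## Analysis of the target

The target is an achiral diaryl ether of two benzoic acids, so the only stereochemical questions in the route are transient ones. Ring A is pentasubstituted, and its atoms are labelled a1 (OCH3), a2 (H), a3 (CO2H), a4 (ether oxygen), a5 (OH) and a6 (Cl). Ring B is tetrasubstituted: b1 (CO2H), b2 (ether oxygen), b3 (H), b4 (CH3), b5 (H) and b6 (OH). The ether oxygen sits between the a3 carboxyl and the a5 hydroxyl on ring A and next to the b1 carboxyl on ring B, so a late diaryl ether coupling would have to join two hindered aryl carbons. Ring A also carries four different heteroatom substituents, and the chlorine at a6 between two oxygens is hard to place by substitution on a benzene ring. Sensitive features are the aryl chloride (which rules out hydrogenolysis), the free phenols, the a1 methyl ether that must survive every deprotection, and the 2,6-dioxygenated benzoic acid of ring B, which tends to decarboxylate when heated in acid. Ring B corresponds to a commercial benzoate, so the real problem is ring A. The strategy rests on one relationship: the carboxyl carbon on a3 and the oxygen on a5 are 1,4 to each other across the a3–a4 bond. If ring A is written as a cyclohexenone, a3 and a4 are both alpha carbons of carbonyl groups, and two such carbons of like polarity can be joined by oxidation.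

## Retrosynthetic reasoning

**17 to 16.** The two carboxyl groups are traced back to methyl esters. Esters of one kind throughout keep the acids inert and match the alcohol used later to install the a1 methoxy group. They are opened last by aqueous base, so the decarboxylation-prone ring B acid appears only at the end.

**16 to 15.** The b6 hydroxyl is traced back to a benzyl ether. Benzyl is chosen because it lies ortho to the b1 ester and can be removed by a chelating Lewis acid, which spares both the aryl chloride and the a1 methyl ether.

**15 to 12.** Ring A is taken back by two hydrogens, one on a3 and one on a4, to chloro enone 12. This turns a benzene ring whose substitution pattern is hard to set into a cyclohexenone in which every carbon has its own reactivity. The forward step must remove these two hydrogens without letting an a3 carbanion expel the aryloxy group from a4.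

**12 to 11.** The a6–Cl bond is cut. In enone 11, a6 is the alpha carbon of a vinylogous ester and the only nucleophilic ring carbon, so the chlorine position is fixed by innate reactivity. In the phenol 15, a2 and a6 would compete, which is why chlorination precedes aromatization.

**11 to 9 (through 10).** The a3–a4 bond is cut, which opens ring A to keto ester 9. This is the only ring bond that joins two carbonyl alpha carbons, so it cannot be made by aldol or Claisen logic but can be made by oxidative coupling of the two enol derivatives in 10. Cutting here leaves the aryloxy group on a CH2 next to a ketone, where no enolate has a leaving group in the beta position. The dangerous beta relationship between a3 and the a4 oxygen therefore arises only as the bond forms, under non-basic conditions. The forward reaction has to favour ring closure over dimerization and over oxidation of ring B.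

**9 to 8.** The a1–O bond of the enol ether is cut, leading to ynone 8. Conjugate addition of the alcohol places the methoxy group on the beta carbon only, whereas O-methylation of a 1,3-diketone could not tell a1 from a5. The forward step must give the E isomer, in which a2 and a5 are cis.

**8 to 6 + 7.** The a5–a6 bond between the acyl carbon and the alkyne is cut. Acid chloride 6 supplies a4 and a5 with the ether already in place, and commercial alkyne 7 supplies a6, a1, a2, a3 and the ester carbon.

**6 to 5 to 4.** These are functional group changes at the carbon that becomes a5. A tert-butyl ester is used because acid removes it without touching the methyl benzoate or the benzyl ether.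

**4 to 2 + 3.** The bond between the ether oxygen and a4 is cut while a4 is still a primary sp3 carbon. The hindered diaryl ether is thus made by a plain phenol alkylation with bromo ester 3, not by an aryl–oxygen coupling.

**2 to 1.** One of the two equivalent phenols of commercial benzoate 1 is benzylated. Once one is alkylated, the other is held in a hydrogen bond to the ester carbonyl, which makes monoprotection practical.

## Alternatives that were turned down

**Alternative 1:** Ring B is cut at b6–b1, b2–b3 and b4–b5 into three alkynes: aryl alkynyl ether A2 (carrying a finished, protected ring A), dipropan-2-yl ethynylboronate A3 and propyne A4. In the forward sense A2 and A3 exchange an alkoxy group on boron, and the B–O tethered diyne is cyclotrimerized with A4 under ruthenium catalysis to benzoxaborole A1, whose C–B bond at b6 is the masked phenol.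
- For: it is convergent, catalytic, and sets all ring B substituents in one step; the tether fixes b1 next to b6. On convergence it is stronger than the chosen route.
- Against: ring A must first be made as a fully substituted phenol, with the a6 chlorine placed between two oxygens by arene chemistry. A2 is an ynol ether of a di-ortho-substituted phenol, which is hard to prepare and acid-labile. Whether the methyl ends at b4 or b3 depends on the insertion of the untethered alkyne A4, which the tether does not control. After A1, the C–B bond and two benzylic CH2O groups (a3 and b1 carboxyl carbons) must all be oxidized next to an electron-rich phenol, and silyl and benzyl groups removed.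
- In its place the chosen strategy buys ring B, keeps both carboxyls at the ester level, and lets the ring A pattern, chlorine included, come from the chain.

**Alternative 2:** Ring B is cut at b4–b5 and b6–b1 into pyrone ester A6 (with a finished ring A on its C4 oxygen) and 1,1-dimethoxyethene A7. On heating, A7 adds across C6 and C3 of A6, the lactone bridge is expelled as gas, one acetal oxygen is lost as its alcohol, and benzoate A5 results.
- For: the reaction type is well established for pyrones with a 3-carbonyl group, the regiochemistry follows from polarity, and both carboxyls are already esters. The extra methyl ether at b6 lies ortho to the b1 ester and could be cleaved together with the benzyl ether by a chelating Lewis acid, so the endgame is as short as the chosen one. The key step is on firmer ground than the anodic closure; on that point this alternative is stronger.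
- Against: it also needs the complete ring A phenol from a separate multi-step arene synthesis with the same chlorine problem. A6 must be made by addition–elimination of that di-ortho-substituted, hydrogen-bonded phenol to an activated pyrone. The electron-donating aryloxy group on C4 lowers the reactivity of the pyrone as an electron-poor diene. Two methyl ethers (a1 and b6) must be distinguished at the end.
- In its place the chosen strategy needs no separate ring A synthesis and makes the hindered ether by simple alkylation.

**Alternative 3:** Ring B is cut at b6–b1 and b2–b3 (ketene–alkyne (2+2) cycloaddition) and at b5–b6 (electrocyclization) into aryl alkynyl ether A9 and 3-methylcyclobut-2-en-1-one A10. Heating opens A10 to a vinylketene, which adds to A9; four-electron ring opening and six-electron closure give phenol A8.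
- For: one metal-free thermal operation delivers b6 as a free phenol, and the polarity of the ynol ether places the ether oxygen meta and the CH2O carbon ortho to it, as required. The key step is a known reaction type and is at least as certain as the chosen one.
- Against: A9 has the same access and stability problems as A2. A10 is volatile and must be prepared. Both carboxyl carbons are at the alcohol level, so two late oxidations are needed, one of them on an ortho-hydroxybenzyl alcohol that can ionize on deprotection.
- In step economy and endgame it is clearly weaker than the chosen route, which keeps both acids as esters.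

Key step: step 7

Remark on the chemistry: 11 and 12 are racemic and drawn as the trans isomer (1R,6S shown). The route does not depend on this assignment, because both centres are destroyed in step 9.

## Route

Step 1
Reactants: 1 methyl 2,6-dihydroxy-4-methylbenzoate
Product: 2 methyl 2-(benzyloxy)-6-hydroxy-4-methylbenzoate
Conditions: BnBr (1.0 equiv), K2CO3 (1.1 equiv), acetone, reflux
Reagents that add atoms: benzyl bromide, BrCc1ccccc1
Why: Williamson ether synthesis on one of two equivalent phenols. After the first alkylation the remaining hydroxyl is locked in a hydrogen bond to the ester carbonyl and is a much poorer nucleophile, so one equivalent of halide should stop at the monoether.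

Step 2
Reactants: 2 methyl 2-(benzyloxy)-6-hydroxy-4-methylbenzoate; 3 tert-butyl bromoacetate
Product: 4 methyl 2-(benzyloxy)-6-(2-tert-butoxy-2-oxoethoxy)-4-methylbenzoate
Conditions: K2CO3, DMF, 60 °C
Reagents that add atoms: none
Why: Williamson alkylation of the hydrogen-bonded phenol with a reactive alpha-bromo ester in a dipolar solvent. The bond from the ether oxygen to the future a4 is made at a primary sp3 carbon, which avoids any hindered aryl–oxygen coupling.

Step 3
Reactants: 4 methyl 2-(benzyloxy)-6-(2-tert-butoxy-2-oxoethoxy)-4-methylbenzoate
Product: 5 [3-(benzyloxy)-2-(methoxycarbonyl)-5-methylphenoxy]acetic acid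
Conditions: CF3CO2H/CH2Cl2 1:3, 0 °C to rt
Reagents that add atoms: none
Why: Acidolysis of the tert-butyl ester through the tert-butyl cation, which leaves as 2-methylpropene. The methyl benzoate and the benzyl ether are stable to these conditions.

Step 4
Reactants: 5 [3-(benzyloxy)-2-(methoxycarbonyl)-5-methylphenoxy]acetic acid
Product: 6 methyl 2-(benzyloxy)-6-(2-chloro-2-oxoethoxy)-4-methylbenzoate
Conditions: (COCl)2, DMF (cat.), CH2Cl2, 0 °C to rt; concentrate
Reagents that add atoms: oxalyl chloride, O=C(Cl)C(=O)Cl
Why: Acid chloride formation through the Vilsmeier-type chloroiminium species. No Lewis acid is present, so the aryloxyacetyl chloride should not cyclize onto ring B.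

Step 5
Reactants: 6 methyl 2-(benzyloxy)-6-(2-chloro-2-oxoethoxy)-4-methylbenzoate; 7 methyl pent-4-ynoate
Product: 8 methyl 2-(benzyloxy)-6-[(7-methoxy-2,7-dioxohept-3-yn-1-yl)oxy]-4-methylbenzoate
Conditions: PdCl2(PPh3)2 (2 mol%), CuI (4 mol%), Et3N (1.05 equiv), THF, rt
Reagents that add atoms: none
Why: Acyl Sonogashira coupling: the acid chloride adds oxidatively to zerovalent palladium formed in situ, the alkynylcopper species made with CuI transmetalates, and reductive elimination gives the ynone (bond a5–a6). Only one equivalent of amine is used, to limit ketene formation from the aryloxyacetyl chloride.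

Step 6
Reactants: 8 methyl 2-(benzyloxy)-6-[(7-methoxy-2,7-dioxohept-3-yn-1-yl)oxy]-4-methylbenzoate
Product: 9 methyl 2-(benzyloxy)-6-{[(3E)-4,7-dimethoxy-2,7-dioxohept-3-en-1-yl]oxy}-4-methylbenzoate
Conditions: NaOMe (10 mol%), MeOH, 0 °C to rt
Reagents that add atoms: methanol, CO
Why: Oxa-Michael addition of methoxide to the beta carbon of the ynone puts the methoxy group on a1 only. The addition is reversible, so the more stable E isomer (methoxy trans to the acyl group, a2 and a5 cis) should accumulate. Methoxide in methanol leaves methyl esters unchanged.

Step 7
Reactants: 9 methyl 2-(benzyloxy)-6-{[(3E)-4,7-dimethoxy-2,7-dioxohept-3-en-1-yl]oxy}-4-methylbenzoate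
Product: 11 methyl 2-(benzyloxy)-6-{[(1RS,6SR)-4-methoxy-6-(methoxycarbonyl)-2-oxocyclohex-3-en-1-yl]oxy}-4-methylbenzoate, via bis(trimethylsilyl) triene 10 (not isolated)
Conditions: LiN(iPr)2 (2.3 equiv), Me3SiCl (4 equiv), THF, −78 °C; concentrate, pentane, filter; then reticulated vitreous carbon anode, Pt cathode, undivided cell, constant current (2.1 F/mol), LiClO4 (0.1 M), 2,6-lutidine, MeOH/CH2Cl2 1:9, 5 mM, 0 °C
Reagents that add atoms: none
Why: Lithium diisopropylamide with Me3SiCl present removes the kinetic protons at a4 (alpha to the ketone and the aryloxy oxygen, taken first) and at a3 (alpha to the ester) and gives 10; the ketone is masked before the ester enolate exists, so no aldol closure onto a5 can occur. At the anode the 1-aryloxy-2-silyloxy-4-methoxydiene, the most electron-rich pi system, loses one electron, the radical cation is attacked at a4 by the nucleophilic a3 carbon of the ketene silyl acetal, the resulting alpha-silyloxyallyl radical loses a second electron, and both silyl groups pass to methanol to leave the ester and the 3-methoxycyclohexenone. The closest known reaction type is the anodic or chemical one-electron oxidative coupling of silyl enol ethers with ketene silyl acetals or enol ethers to 1,4-dicarbonyl compounds, which has been used for ring closures. The six-membered ring closes 6-endo with respect to the diene (a4, a5, a6 and a1 all in the ring) and 6-exo with respect to the ketene acetal (ester carbon outside); the only other closures open to a3 (onto a6 or a1) would give four- or three-membered rings. The E enol ether holds a2 and a5 cis on the a1–a6 double bond, the geometry the ring requires. The two new stereocentres a3 and a4 are expected trans (aryloxy and ester groups pseudo-equatorial, and a4 can equilibrate through the enol), but no control is needed because both become sp2 in step 9. Chemoselectivity rests on the oxidation potentials of the two enol derivatives, which lie well below that of the benzyloxyarene and are reached first at low constant current density, and the 5 mM dilution favours ring closure over dimerization. The aryl ether is safe because the beta relationship between the a3 carbon and the a4 aryloxy group arises only once the bond exists, with no base present.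

Step 8
Reactants: 11 methyl 2-(benzyloxy)-6-{[(1RS,6SR)-4-methoxy-6-(methoxycarbonyl)-2-oxocyclohex-3-en-1-yl]oxy}-4-methylbenzoate
Product: 12 methyl 2-(benzyloxy)-6-{[(1RS,6SR)-3-chloro-4-methoxy-6-(methoxycarbonyl)-2-oxocyclohex-3-en-1-yl]oxy}-4-methylbenzoate
Conditions: N-chlorosuccinimide (1.05 equiv), CH2Cl2, 0 °C to rt
Reagents that add atoms: N-chlorosuccinimide, O=C1CCC(=O)N1Cl
Why: Electrophilic chlorination of a vinylogous ester at its alpha carbon: a6 is the only enol-ether-type carbon of 11 and should react faster than the ester-deactivated ring B. Chlorinating before aromatization avoids the a2/a6 competition that a phenol would show.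

Step 9
Reactants: 12 methyl 2-(benzyloxy)-6-{[(1RS,6SR)-3-chloro-4-methoxy-6-(methoxycarbonyl)-2-oxocyclohex-3-en-1-yl]oxy}-4-methylbenzoate
Product: 15 methyl 2-[3-(benzyloxy)-2-(methoxycarbonyl)-5-methylphenoxy]-4-chloro-3-hydroxy-5-methoxybenzoate, via alpha-bromo ketone 13 (not isolated), via cyclohexadienone 14 (not isolated)
Conditions: LiN(SiMe3)2 (1.1 equiv), THF, −78 °C; N-bromosuccinimide (1.05 equiv), −78 °C to rt
Reagents that add atoms: none
Why: LiN(SiMe3)2 removes the a4 proton (alpha to the ketone and to the aryloxy oxygen) much faster than the ester alpha proton at a3, and N-bromosuccinimide brominates the kinetic enolate at a4, a6 being blocked by chlorine (alpha-halogenation of a ketone enolate). On warming, the N-lithiated succinimide removes the a3 proton, and bromide, a far better leaving group than the aryloxide on the same carbon, departs (dehydrobromination) to give dienone 14. Tautomerization through loss of an a2 proton gives phenol 15, and both stereocentres vanish.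

Step 10
Reactants: 15 methyl 2-[3-(benzyloxy)-2-(methoxycarbonyl)-5-methylphenoxy]-4-chloro-3-hydroxy-5-methoxybenzoate
Product: 16 methyl 4-chloro-3-hydroxy-2-[3-hydroxy-2-(methoxycarbonyl)-5-methylphenoxy]-5-methoxybenzoate
Conditions: BCl3 (3 equiv), C6HMe5 (3 equiv), CH2Cl2, −78 to 0 °C; H2O
Reagents that add atoms: none
Why: Lewis acid debenzylation: BCl3 is chelated by the ester carbonyl and the ortho benzyloxy oxygen and cleaves the O–benzyl bond, while pentamethylbenzene traps the benzyl cation so that neither ring is C-benzylated. The a1 methyl ether is not ortho to a carbonyl group and should survive at this temperature, and the aryl chloride is untouched.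

Step 11
Reactants: 16 methyl 4-chloro-3-hydroxy-2-[3-hydroxy-2-(methoxycarbonyl)-5-methylphenoxy]-5-methoxybenzoate
Product: 17 2-(6-carboxy-3-chloro-2-hydroxy-4-methoxyphenoxy)-6-hydroxy-4-methylbenzoic acid
Conditions: LiOH·H2O (10 equiv), THF/MeOH/H2O, 60 °C; then 1 M HCl, 0 °C
Reagents that add atoms: lithium hydroxide, [Li+].[OH-]
Why: Saponification of both methyl esters by acyl–oxygen cleavage. The ring A ester has one ortho substituent and should hydrolyse readily; the ring B ester between two ortho oxygens needs the excess base and the heating. Cold acidification avoids decarboxylation of the 2,6-dioxygenated acid.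

## Compound list

1 | methyl 2,6-dihydroxy-4-methylbenzoate | COC(=O)c1c(O)cc(C)cc1O | starting material
2 | methyl 2-(benzyloxy)-6-hydroxy-4-methylbenzoate | COC(=O)c1c(O)cc(C)cc1OCc1ccccc1 | intermediate
3 | tert-butyl bromoacetate | CC(C)(C)OC(=O)CBr | starting material
4 | methyl 2-(benzyloxy)-6-(2-tert-butoxy-2-oxoethoxy)-4-methylbenzoate | COC(=O)c1c(OCC(=O)OC(C)(C)C)cc(C)cc1OCc1ccccc1 | intermediate
5 | [3-(benzyloxy)-2-(methoxycarbonyl)-5-methylphenoxy]acetic acid | COC(=O)c1c(OCC(=O)O)cc(C)cc1OCc1ccccc1 | intermediate
6 | methyl 2-(benzyloxy)-6-(2-chloro-2-oxoethoxy)-4-methylbenzoate | COC(=O)c1c(OCC(=O)Cl)cc(C)cc1OCc1ccccc1 | intermediate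
7 | methyl pent-4-ynoate | C#CCCC(=O)OC | starting material
8 | methyl 2-(benzyloxy)-6-[(7-methoxy-2,7-dioxohept-3-yn-1-yl)oxy]-4-methylbenzoate | COC(=O)CCC#CC(=O)COc1cc(C)cc(OCc2ccccc2)c1C(=O)OC | intermediate
9 | methyl 2-(benzyloxy)-6-{[(3E)-4,7-dimethoxy-2,7-dioxohept-3-en-1-yl]oxy}-4-methylbenzoate | COC(=O)CC/C(OC)=C\C(=O)COc1cc(C)cc(OCc2ccccc2)c1C(=O)OC | intermediate
10 | methyl 2-(benzyloxy)-6-({(3E)-4,7-dimethoxy-2,7-bis[(trimethylsilyl)oxy]hepta-1,3,6-trien-1-yl}oxy)-4-methylbenzoate (geometry of the two new double bonds not defined) | COC(O[Si](C)(C)C)=CC/C(OC)=C\C(O[Si](C)(C)C)=COc1cc(C)cc(OCc2ccccc2)c1C(=O)OC | intermediate (not isolated)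
11 | methyl 2-(benzyloxy)-6-{[(1RS,6SR)-4-methoxy-6-(methoxycarbonyl)-2-oxocyclohex-3-en-1-yl]oxy}-4-methylbenzoate (trans, racemic, one enantiomer drawn) | COC1=CC(=O)[C@H](Oc2cc(C)cc(OCc3ccccc3)c2C(=O)OC)[C@@H](C(=O)OC)C1 | intermediate
12 | methyl 2-(benzyloxy)-6-{[(1RS,6SR)-3-chloro-4-methoxy-6-(methoxycarbonyl)-2-oxocyclohex-3-en-1-yl]oxy}-4-methylbenzoate (trans, racemic, one enantiomer drawn) | COC1=C(Cl)C(=O)[C@H](Oc2cc(C)cc(OCc3ccccc3)c2C(=O)OC)[C@@H](C(=O)OC)C1 | intermediate
13 | methyl 2-(benzyloxy)-6-{[1-bromo-3-chloro-4-methoxy-6-(methoxycarbonyl)-2-oxocyclohex-3-en-1-yl]oxy}-4-methylbenzoate (mixture of diastereomers, racemic) | COC1=C(Cl)C(=O)C(Br)(Oc2cc(C)cc(OCc3ccccc3)c2C(=O)OC)C(C(=O)OC)C1 | intermediate (not isolated)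
14 | methyl 2-(benzyloxy)-6-{[5-chloro-4-methoxy-2-(methoxycarbonyl)-6-oxocyclohexa-1,4-dien-1-yl]oxy}-4-methylbenzoate | COC1=C(Cl)C(=O)C(Oc2cc(C)cc(OCc3ccccc3)c2C(=O)OC)=C(C(=O)OC)C1 | intermediate (not isolated)
15 | methyl 2-[3-(benzyloxy)-2-(methoxycarbonyl)-5-methylphenoxy]-4-chloro-3-hydroxy-5-methoxybenzoate | COC(=O)c1cc(OC)c(Cl)c(O)c1Oc1cc(C)cc(OCc2ccccc2)c1C(=O)OC | intermediate
16 | methyl 4-chloro-3-hydroxy-2-[3-hydroxy-2-(methoxycarbonyl)-5-methylphenoxy]-5-methoxybenzoate | COC(=O)c1cc(OC)c(Cl)c(O)c1Oc1cc(C)cc(O)c1C(=O)OC | intermediate
17 | 2-(6-carboxy-3-chloro-2-hydroxy-4-methoxyphenoxy)-6-hydroxy-4-methylbenzoic acid | COc1cc(C(=O)O)c(Oc2cc(C)cc(O)c2C(=O)O)c(O)c1Cl | target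

## Step count and risk

Total step count: 11 steps. Longest linear sequence: 11 steps (1 to 17); 3 and 7 enter as bought building blocks.

**Step 7 (key step).**
- What may go wrong: the ketene silyl acetal may lose its silyl group by solvolysis before electron transfer, which returns 9. Intermolecular coupling may compete despite dilution. The radical cation may lose a proton instead of being trapped, because a six-membered closure onto a carbon bearing an aryloxy group is slower than the five-membered closures usually run this way.
- Fallback: this leaves the electrode and the silyl groups and uses inner-sphere oxidation of metal enolates. Setting out from 9, two equivalents of lithium diisopropylamide in THF at −78 °C (ketone first, then ester) give the dilithium bis-enolate of 9 F1, which is oxidized in the same flask with two equivalents of Fe(acac)3. Coupling of the two enolate carbons returns to the route at 11.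

**Step 9.**
- What may go wrong: competing removal of the a3 proton before bromination would expel the aryloxide from a4 (E1cB) and break the ether link between the rings. Proton transfer to the extended enolate would send bromine to a2.
- Fallback: base-free dehydrogenation. Setting out from 12, DDQ with catalytic toluenesulfonic acid in dioxane at 80 °C abstracts hydride from the dienol and, after proton loss and tautomerization, returns to the route at 15 (no new compound, F0).

**Step 5.**
- What may go wrong: the amine may dehydrochlorinate 6 to an aryloxyketene, which dimerizes or is captured, and the alkyne may homocouple under copper catalysis.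
- Fallback: amine-free acyl Stille coupling. Setting out from 7, heating with tributyl(methoxy)stannane gives methyl 5-(tributylstannyl)pent-4-ynoate F2, which is coupled with 6 under PdCl2(PPh3)2 in dioxane to return to the route at 8.

**Step 6.**
- What may go wrong: methoxide may isomerize the ynone to an allenyl ketone through the propargylic a2 protons, a second addition may give the beta,beta-dimethoxy ketone, and some Z isomer may persist.
- Fallback: the alkyne is removed before any base is used. Setting out from 8, NaI in acetic acid adds hydrogen iodide anti across the triple bond to give methyl 2-(benzyloxy)-6-{[(3Z)-4-iodo-7-methoxy-2,7-dioxohept-3-en-1-yl]oxy}-4-methylbenzoate F3. One equivalent of NaOMe in methanol at 0 °C then replaces iodide by addition–elimination and returns to the route at 9.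

**Step 11.**
- What may go wrong: acyl–oxygen cleavage of the ring B ester may stall, because the carbonyl is flanked by two ortho oxygens and deactivated by the ortho phenoxide. Forcing the hydrolysis and acidifying risks decarboxylation at b1.
- Fallback: cleave the methyl–oxygen bond instead. Setting out from 16, LiSCH2CH2CH3 in HMPA at room temperature demethylates both esters by SN2 attack at the methyl carbon, which is insensitive to ortho hindrance and leaves the a1 aryl methyl ether alone at this temperature. Cold acidification returns to the route at 17 (no new compound, F0).

## Further compounds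

F1 | step 7 | dilithium (3E)-1-[3-(benzyloxy)-2-(methoxycarbonyl)-5-methylphenoxy]-4,7-dimethoxyhepta-1,3,6-triene-2,7-bis(olate) | [Li+].[Li+].COC([O-])=CC/C(OC)=C\C([O-])=COc1cc(C)cc(OCc2ccccc2)c1C(=O)OC
F0 | step 9 | none | none
F2 | step 5 | methyl 5-(tributylstannyl)pent-4-ynoate | CCCC[Sn](CCCC)(CCCC)C#CCCC(=O)OC
F3 | step 6 | methyl 2-(benzyloxy)-6-{[(3Z)-4-iodo-7-methoxy-2,7-dioxohept-3-en-1-yl]oxy}-4-methylbenzoate | COC(=O)CC/C(I)=C/C(=O)COc1cc(C)cc(OCc2ccccc2)c1C(=O)OC
F0 | step 11 | none | none
A1 | alternative 1 | 4-[2-(benzyloxy)-6-({[tert-butyl(dimethyl)silyl]oxy}methyl)-3-chloro-4-methoxyphenoxy]-6-methyl-1-(propan-2-yloxy)-1,3-dihydro-2,1-benzoxaborole | CC(C)OB1OCc2c1cc(C)cc2Oc1c(CO[Si](C)(C)C(C)(C)C)cc(OC)c(Cl)c1OCc1ccccc1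
A2 | alternative 1 | 3-[2-(benzyloxy)-6-({[tert-butyl(dimethyl)silyl]oxy}methyl)-3-chloro-4-methoxyphenoxy]prop-2-yn-1-ol | OCC#COc1c(CO[Si](C)(C)C(C)(C)C)cc(OC)c(Cl)c1OCc1ccccc1
A3 | alternative 1 | dipropan-2-yl ethynylboronate | CC(C)OB(OC(C)C)C#C
A4 | alternative 1 | propyne | CC#C
A5 | alternative 2 | methyl 3-(benzyloxy)-4-chloro-5-methoxy-2-[3-methoxy-2-(methoxycarbonyl)-5-methylphenoxy]benzoate | COC(=O)c1c(OC)cc(C)cc1Oc1c(C(=O)OC)cc(OC)c(Cl)c1OCc1ccccc1
A6 | alternative 2 | methyl 4-[2-(benzyloxy)-3-chloro-4-methoxy-6-(methoxycarbonyl)phenoxy]-6-methyl-2-oxo-2H-pyran-3-carboxylate | COC(=O)C1=C(Oc2c(C(=O)OC)cc(OC)c(Cl)c2OCc2ccccc2)C=C(C)OC1=O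
A7 | alternative 2 | 1,1-dimethoxyethene | C=C(OC)OC
A8 | alternative 3 | 3-[2-(benzyloxy)-6-({[tert-butyl(dimethyl)silyl]oxy}methyl)-3-chloro-4-methoxyphenoxy]-2-({[tert-butyl(dimethyl)silyl]oxy}methyl)-5-methylphenol | COc1cc(CO[Si](C)(C)C(C)(C)C)c(Oc2cc(C)cc(O)c2CO[Si](C)(C)C(C)(C)C)c(OCc2ccccc2)c1Cl
A9 | alternative 3 | tert-butyl({3-[2-(benzyloxy)-6-({[tert-butyl(dimethyl)silyl]oxy}methyl)-3-chloro-4-methoxyphenoxy]prop-2-yn-1-yl}oxy)dimethylsilane | CC(C)(C)[Si](C)(C)OCC#COc1c(CO[Si](C)(C)C(C)(C)C)cc(OC)c(Cl)c1OCc1ccccc1
A10 | alternative 3 | 3-methylcyclobut-2-en-1-one | CC1=CC(=O)C1
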